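Remark on the chemistry: the SMILES is read as the (R)-carbinol with Z geometry at both disubstituted olefins. Locants used below:
- Thiazole: S1, C2, N3, C4, C5.
- Chain on thiazole C2: C7 (quaternary, two methyls), C8 (carbinol, oxygen O8), C9, C10=C11, C12(=CH2), C13, C14, N15.
- Chain on thiazole C4: C1′ to C6′.

## Analysis of the target

Mycothiazole (18) is an open-chain polyene hung on a single ring, a 2,4-disubstituted 1,3-thiazole. C2 carries the chain C7–C14, which ends in a methyl carbamate on N15, and C4 carries a (2′Z)-hexa-2′,5′-dienyl chain. The only stereocentre is the (R)-carbinol C8. It is neopentylic, because C7 is quaternary and bears thiazole C2, and nothing else in the molecule can relay stereochemistry to it, so it must be set absolutely. The real stereochemical load is the two Z olefins.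

C10=C11 is Z and conjugated with the 1,1-disubstituted C12=CH2. This diene is twisted by allylic strain, less stable than its E isomer, and sensitive to acid, radicals and metal hydrides. The C1′–C6′ 1,4-diene holds one CH2 that is allylic and thiazolylic and one that is bis-allylic. Base or metal hydride therefore moves its double bonds into conjugation, and its terminal vinyl group competes in any olefin chemistry. The difficulty is geometry and chemoselectivity among five C=C bonds of four kinds, next to a hindered free alcohol.

The feature that the route exploits is this. O8 and the carbamate carbonyl on N15 are bridged by C8–C14. Replacing the OMe group by O8 closes a ten-membered 1-oxa-3-azacyclodec-7-en-2-one ring (O8, C=O, N15, C14, C13, C12, C11, C10, C9, C8), in which C10=C11 is endocyclic and C12=CH2 exocyclic. The triad C10=C11–C12(=CH2) is also the retron of an enyne metathesis between a terminal alkene (C10) and a terminal alkyne (C11≡C12).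

## Retrosynthetic reasoning

**C2′=C3′ is cut first (18 ⇒ 15 + 17, from 16).** The skipped diene is the most fragile part, and its vinyl end would compete in the metathesis. It is therefore made in the last step, by a Z-selective Wittig reaction that adds the last four carbons at once. The forward reaction must outrun enolisation of the heteroarylacetaldehyde 15.

**15 ⇒ 14.** This is only an adjustment of oxidation level. The ester in 14 is a metathesis-inert placeholder for the C1′–C6′ chain, and it is built in during thiazole formation at no extra cost.

**14 ⇒ 13 is a reconnection, not a cut.** The methoxy group on the carbamate carbonyl is exchanged for O8, which leads back to the ten-membered cyclic carbamate 13. In the forward sense, methanolysis frees the hindered alcohol and completes the methyl carbamate in one step. The tether therefore contains no sacrificial atom and also protects O8.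

**13 ⇒ 11 (through 12) is the key disconnection.** C10=C11 and C12=CH2 are cut together. 13 is a constitutional isomer of the acyclic enyne 11, and the ring-closing enyne metathesis makes both diene double bonds. The bonds are cut here because the ring supplies the Z geometry. The untethered intermolecular version of the same reorganisation has no element that controls geometry and normally favours E. The precursor holds no diene, no Z olefin and no ring.

**11 ⇒ 7 + 8.** The O8–C(=O) bond is cut. The isocyanate 10, made from acid 8 through acyl azide 9 by a Curtius rearrangement, brings N15, C11–C14 and the carbonyl in one addition to the alcohol 7.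

**7 ⇒ 5 ⇒ 4.** The C8–C9 bond is cut by an asymmetric allylboration, which sets C8. The aldehyde 5 has no α-hydrogen and comes from the neopentyl alcohol 4 by oxidation.

**4 ⇒ 2 + 3, and 2 ⇒ 1.** The thiazole is cut at S1–C5 and N3–C4 (Hantzsch). Thioamide 2 brings C7 with its two methyl groups, and chloroketone 3 brings C4, C5 and the ester handle. Thioamide 2 comes from the commercial nitrile 1.

## Alternatives that were turned down

Alternative 1: This is the textbook cut, at the C11–C12 σ-bond between the two sp2 carbons of the diene.
- Forward key step: Stille- or Suzuki-type coupling of the (Z)-alkenyl iodide A1 with the 2-metallated butenyl carbamate A2.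
- The coupling only transfers geometry that has to be created elsewhere. A1 needs protection of O8, oxidative cleavage of the allyl group of 7, and a Stork–Zhao olefination on a β-silyloxy aldehyde that is prone to elimination.
- A2 needs an internal (Markovnikov) hydrometallation of a terminal alkyne, which is against the normal regiochemical preference.
- A deprotection follows the coupling. About twice as many operations are spent between 7 and 14, with stoichiometric tin, and none of the molecule's own functionality is used.

Alternative 2: This cut takes C8–C9 together with a temporary O8–C12 bond, and later C13–C14 next to nitrogen.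
- Forward key step: catalytic asymmetric hetero-Diels–Alder reaction of aldehyde A3 with a 1-alkoxydiene, then oxidation to the dihydropyranone A4. This sets C8 and the cis C10=C11 together.
- A4 is then opened by double silylmethyl-cerium addition and Peterson elimination to the 2-(silylmethyl)diene A5. A5 is aminomethylated with a C1 N-acyliminium ion (aza-Sakurai).
- The carbonyl of A3 sits next to the quaternary C7 and is a poor heterodienophile for a weakly activated diene.
- The last C–C bond formation passes through a C12 cation that is allylic and delocalised to C10. The Z geometry can leak, and the free O8 can trap the cation as a cyclic ether.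
- The thiazole nitrogen binds the Lewis acid.
- The organocerium step forces the fragile hexadienyl chain to be carried from the start. The risk therefore sits in three places instead of one.

Alternative 3: This cut goes through the heterocycle (S1–C5 and N3–C4) at the end, in the spirit of the biosynthetic insertion of a cysteine unit between two polyketide halves.
- Forward key step: Hantzsch condensation of the fully elaborated thioamide A6 with the bromoketone A7.
- The CH2 of A7 between the carbonyl and the Z olefin is doubly activated, so migration into conjugation is expected before or during the condensation.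
- The acid set free and the dehydration step threaten the twisted Z diene of A6.
- The cut is convergent but solves neither Z olefin. Both problems are only moved into the fragment syntheses.

Key step: step 6

## Route

Step 1
Reactants: 1 3-hydroxy-2,2-dimethylpropanenitrile
Product: 2 3-hydroxy-2,2-dimethylpropanethioamide
Conditions: (EtO)2P(S)SH, H2O, THF, 70 °C
Reagents that add atoms: O,O-diethyl dithiophosphoric acid, CCOP(=S)(S)OCC
Why: Acid-promoted thiolysis of a nitrile: the dithiophosphoric acid protonates the nitrile and adds through sulfur, and water cleaves the S–P bond of the thioimidate to release the primary thioamide. The method is established for hindered aliphatic nitriles and should leave the neopentyl alcohol untouched.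

Step 2
Reactants: 2 3-hydroxy-2,2-dimethylpropanethioamide; 3 methyl 4-chloro-3-oxobutanoate
Product: 4 methyl 2-[2-(1-hydroxy-2-methylpropan-2-yl)-1,3-thiazol-4-yl]acetate
Conditions: MeOH, 65 °C; aq NaHCO3 work-up
Reagents that add atoms: none
Why: Hantzsch thiazole synthesis: sulfur displaces chloride (S1–C5), nitrogen condenses with the ketone (N3–C4) and dehydration aromatises the ring, so the regiochemistry is fixed by the chloroketone. Methanol as solvent makes ester exchange degenerate.

Step 3
Reactants: 4 methyl 2-[2-(1-hydroxy-2-methylpropan-2-yl)-1,3-thiazol-4-yl]acetate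
Product: 5 methyl 2-[2-(2-methyl-1-oxopropan-2-yl)-1,3-thiazol-4-yl]acetate
Conditions: Dess–Martin periodinane, CH2Cl2, 0 → 23 °C
Reagents that add atoms: none
Why: Dess–Martin oxidation of a primary neopentyl alcohol under neutral conditions, which thiazole and ester tolerate. The aldehyde has no α-hydrogen and can neither enolise nor over-oxidise here.

Step 4
Reactants: 5 methyl 2-[2-(2-methyl-1-oxopropan-2-yl)-1,3-thiazol-4-yl]acetate
Product: 7 methyl 2-{2-[(3R)-3-hydroxy-2-methylhex-5-en-2-yl]-1,3-thiazol-4-yl}acetate, via homoallyl diisopinocampheylborinate 6 (not isolated)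
Conditions: B-allylbis(isopinocampheyl)borane from (−)-α-pinene (salt-free, pentane), Et2O, −100 → −78 °C; then 30 % H2O2, pH 7 buffer, MeOH, 0 °C
Reagents that add atoms: B-allylbis(isopinocampheyl)borane derived from (−)-α-pinene, C=CCB([C@H]1C[C@H]2C[C@@H]([C@@H]1C)C2(C)C)[C@H]1C[C@H]2C[C@@H]([C@@H]1C)C2(C)C
Why: Brown allylboration through a chair Zimmerman–Traxler transition state; the reagent from (−)-α-pinene delivers allyl to the Re face of 5, which gives (R) at C8 because the quaternary C7 outranks the allyl CH2. α,α-Dimethyl aldehydes and thiazole-bearing aldehydes are established substrates, the ester is inert at this temperature, and the buffered peroxide work-up spares it.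

Step 5
Reactants: 7 methyl 2-{2-[(3R)-3-hydroxy-2-methylhex-5-en-2-yl]-1,3-thiazol-4-yl}acetate; 8 pent-4-ynoic acid
Product: 11 methyl 2-{2-[(3R)-3-(but-3-yn-1-ylcarbamoyloxy)-2-methylhex-5-en-2-yl]-1,3-thiazol-4-yl}acetate, via pent-4-ynoyl azide 9 (not isolated), via 4-isocyanatobut-1-yne 10 (not isolated)
Conditions: 8, DPPA, Et3N, PhMe, 23 → 85 °C; then 7, dibutyltin dilaurate (10 mol %), 85 °C
Reagents that add atoms: diphenylphosphoryl azide, [N-]=[N+]=NP(=O)(Oc1ccccc1)Oc1ccccc1
Why: Curtius rearrangement of the acyl azide followed by tin-catalysed addition of the hindered secondary alcohol to the isocyanate; the C8–O bond is not touched, so (R) is kept. A copper catalyst is avoided because azide and terminal alkyne are present together.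

Step 6
Reactants: 11 methyl 2-{2-[(3R)-3-(but-3-yn-1-ylcarbamoyloxy)-2-methylhex-5-en-2-yl]-1,3-thiazol-4-yl}acetate
Product: 13 methyl 2-(2-{2-[(7Z,10R)-6-methylidene-2-oxo-1-oxa-3-azacyclodec-7-en-10-yl]propan-2-yl}-1,3-thiazol-4-yl)acetate, via triene carbamate 12 (not isolated)
Conditions: Grubbs II (5 mol %), C2H4 (1 atm), CH2Cl2, 23 °C; then Ar purge, dilution with PhMe to 1 mM, Hoveyda–Grubbs II (10 mol %), 1,4-benzoquinone (10 mol %), 80 °C
Reagents that add atoms: ethene, C=C (one of its CH2 groups becomes the methylidene on C12)
Why: Ruthenium-carbene enyne metathesis in two stages in one flask: under ethene the methylidene adds to the terminal alkyne of 11 with CH2 going to the substituted carbon C12, and ethene releases the resulting vinylcarbene as the 2-substituted butadiene 12. After purging and dilution the catalyst loads on the unhindered C10 terminus and closes onto the monosubstituted end (C11) of the diene with loss of ethene, so the net change 11 → 13 is an isomerisation that forms C10=C11 and C12=CH2 and equals an endo-mode ring-closing enyne metathesis. The closest known reaction types are the ethene-mediated tandem cross/ring-closing enyne metathesis to macrocyclic 1,3-dienes and the ring-closing metathesis of ten-membered lactones. One ring is closed, the ten-membered 1-oxa-3-azacyclodec-7-en-2-one, by diene-ene closure with both former alkyne carbons endocyclic and the new methylidene exocyclic. No stereocentre is made and C8 is not touched; the element that is set is the C10=C11 geometry, and the ring controls it: the planar, fully extended C8–O–C(=O)–N–C14 unit holds C8 and C14 about 5 Å apart, a gap that the C9–C13 bridge should span without strain only as a U with a cis olefin, in line with the lower energy of Z- over E-cyclodecene, and the NHC catalyst at 80 °C lets the ring olefin equilibrate towards this minimum. Site selectivity is needed between the vinyl end and the 1,1-disubstituted C12=CH2 of 12; the latter is sterically slower and would give a nine-membered ring with a trisubstituted olefin. Ring closure has to beat oligomerisation, which 1 mM dilution, removal of ethene and the rotamer restriction by the bulky C7 group next to C8–O should secure. The thiazole nitrogen is shielded by its C2 and C4 substituents, NH carbamates and esters are tolerated, and the metathesis-active hexadienyl chain is deliberately still absent.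

Step 7
Reactants: 13 methyl 2-(2-{2-[(7Z,10R)-6-methylidene-2-oxo-1-oxa-3-azacyclodec-7-en-10-yl]propan-2-yl}-1,3-thiazol-4-yl)acetate
Product: 14 methyl 2-{2-[(3R,5Z)-3-hydroxy-9-(methoxycarbonylamino)-2-methyl-7-methylidenenon-5-en-2-yl]-1,3-thiazol-4-yl}acetate
Conditions: NaOMe (30 mol %), MeOH, 50 °C; aq NH4Cl
Reagents that add atoms: methanol, CO
Why: Base-catalysed transcarbamoylation (alcoholysis of a carbamate): methoxide adds to the ring carbonyl, or the N-anion fragments to an isocyanate that methanol captures, and both channels expel the hindered O8 alkoxide and give the same methyl carbamate. Relief of medium-ring strain and the solvent excess drive the equilibrium, ester exchange is degenerate, and neither the C8–O bond nor the unactivated Z diene is touched.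

Step 8
Reactants: 14 methyl 2-{2-[(3R,5Z)-3-hydroxy-9-(methoxycarbonylamino)-2-methyl-7-methylidenenon-5-en-2-yl]-1,3-thiazol-4-yl}acetate
Product: 15 methyl N-[(4Z,7R)-7-hydroxy-8-methyl-3-methylidene-8-[4-(2-oxoethyl)-1,3-thiazol-2-yl]non-4-en-1-yl]carbamate
Conditions: DIBAL-H (3.3 equiv), CH2Cl2, −78 °C; aq Rochelle salt; used crude at once
Reagents that add atoms: none
Why: Partial ester reduction with DIBAL-H, which stops at the tetrahedral aluminium hemiacetal at −78 °C. The first two equivalents are consumed by OH and NH, and the N-metallated carbamate is far less electrophilic than the ester.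

Step 9
Reactants: 15 methyl N-[(4Z,7R)-7-hydroxy-8-methyl-3-methylidene-8-[4-(2-oxoethyl)-1,3-thiazol-2-yl]non-4-en-1-yl]carbamate; 16 but-3-en-1-yl(triphenyl)phosphonium bromide
Product: 18 mycothiazole (methyl N-[(4Z,7R)-8-{4-[(2Z)-hexa-2,5-dien-1-yl]-1,3-thiazol-2-yl}-7-hydroxy-8-methyl-3-methylidenenon-4-en-1-yl]carbamate), via but-3-enylidenetriphenylphosphorane 17 (not isolated)
Conditions: 16 (4.5 equiv), NaHMDS (4.3 equiv), THF, 0 °C; then 15, −78 → 0 °C
Reagents that add atoms: none
Why: Wittig olefination with a non-stabilised ylide under lithium-free conditions, where kinetic formation of the cis-oxaphosphetane gives the Z olefin C2′=C3′. Excess ylide takes up the OH and NH protons, addition at −78 °C should outrun enolisation, and the ylide is not basic enough to move the new skipped diene, which sees no further reagent.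

## Compound list

1 | 3-hydroxy-2,2-dimethylpropanenitrile | CC(C)(CO)C#N | starting material
2 | 3-hydroxy-2,2-dimethylpropanethioamide | CC(C)(CO)C(N)=S | intermediate
3 | methyl 4-chloro-3-oxobutanoate | COC(=O)CC(=O)CCl | starting material
4 | methyl 2-[2-(1-hydroxy-2-methylpropan-2-yl)-1,3-thiazol-4-yl]acetate | COC(=O)Cc1csc(C(C)(C)CO)n1 | intermediate
5 | methyl 2-[2-(2-methyl-1-oxopropan-2-yl)-1,3-thiazol-4-yl]acetate | COC(=O)Cc1csc(C(C)(C)C=O)n1 | intermediate
6 | (3R)-2-[4-(2-methoxy-2-oxoethyl)-1,3-thiazol-2-yl]-2-methylhex-5-en-3-yl bis(isopinocampheyl)borinate | COC(=O)Cc1csc(C(C)(C)[C@H](OB([C@H]2C[C@H]3C[C@@H]([C@@H]2C)C3(C)C)[C@H]2C[C@H]3C[C@@H]([C@@H]2C)C3(C)C)CC=C)n1 | intermediate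
7 | methyl 2-{2-[(3R)-3-hydroxy-2-methylhex-5-en-2-yl]-1,3-thiazol-4-yl}acetate | COC(=O)Cc1csc(C(C)(C)[C@H](O)CC=C)n1 | intermediate
8 | pent-4-ynoic acid | C#CCCC(=O)O | starting material
9 | pent-4-ynoyl azide | C#CCCC(=O)N=[N+]=[N-] | intermediate
10 | 4-isocyanatobut-1-yne | C#CCCN=C=O | intermediate
11 | methyl 2-{2-[(3R)-3-(but-3-yn-1-ylcarbamoyloxy)-2-methylhex-5-en-2-yl]-1,3-thiazol-4-yl}acetate | COC(=O)Cc1csc(C(C)(C)[C@H](OC(=O)NCCC#C)CC=C)n1 | intermediate
12 | methyl 2-{2-[(3R)-2-methyl-3-(3-methylidenepent-4-en-1-ylcarbamoyloxy)hex-5-en-2-yl]-1,3-thiazol-4-yl}acetate | COC(=O)Cc1csc(C(C)(C)[C@H](OC(=O)NCCC(=C)C=C)CC=C)n1 | intermediate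
13 | methyl 2-(2-{2-[(7Z,10R)-6-methylidene-2-oxo-1-oxa-3-azacyclodec-7-en-10-yl]propan-2-yl}-1,3-thiazol-4-yl)acetate | COC(=O)Cc1csc(C(C)(C)[C@H]2C/C=C\C(=C)CCNC(=O)O2)n1 | intermediate
14 | methyl 2-{2-[(3R,5Z)-3-hydroxy-9-(methoxycarbonylamino)-2-methyl-7-methylidenenon-5-en-2-yl]-1,3-thiazol-4-yl}acetate | COC(=O)Cc1csc(C(C)(C)[C@H](O)C/C=C\C(=C)CCNC(=O)OC)n1 | intermediate
15 | methyl N-[(4Z,7R)-7-hydroxy-8-methyl-3-methylidene-8-[4-(2-oxoethyl)-1,3-thiazol-2-yl]non-4-en-1-yl]carbamate | O=CCc1csc(C(C)(C)[C@H](O)C/C=C\C(=C)CCNC(=O)OC)n1 | intermediate
16 | but-3-en-1-yl(triphenyl)phosphonium bromide | C=CCC[P+](c1ccccc1)(c1ccccc1)c1ccccc1.[Br-] | starting material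
17 | but-3-enylidenetriphenylphosphorane | C=CCC=P(c1ccccc1)(c1ccccc1)c1ccccc1 | intermediate
18 | mycothiazole, methyl N-[(4Z,7R)-8-{4-[(2Z)-hexa-2,5-dien-1-yl]-1,3-thiazol-2-yl}-7-hydroxy-8-methyl-3-methylidenenon-4-en-1-yl]carbamate | C=CC/C=C\Cc1csc(C(C)(C)[C@H](O)C/C=C\C(=C)CCNC(=O)OC)n1 | target

## Step count and least certain steps

Total step count: 9. Longest linear sequence: 9 (1 → 18). Compounds 3, 8 and 16 are commercial and enter directly.

**Step 6 (key step).**
- What may go wrong: ring strain may slow the closure so much that intermolecular metathesis to oligomers takes over. The ring may also close kinetically with poor geometric control and then equilibrate slowly, because a conjugated ring olefin re-enters metathesis reluctantly. Catalyst decay to hydride species may cause olefin migration.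
- Fallback: this sets out from 7 and comes back at 14, with a smaller ring and a different bond.
  - Silylation of 7 with chlorodimethyl(vinyl)silane gives the vinylsilyl ether F1.
  - Ring-closing metathesis gives the six-membered 1,2-oxasilacyclohex-3-ene F2, in which C10=C11 can only be cis.
  - Separately, but-3-yn-1-amine is acylated with methyl chloroformate to methyl but-3-yn-1-ylcarbamate F3. Markovnikov hydroiodination of F3 gives methyl (3-iodobut-3-en-1-yl)carbamate F4.
  - A fluoride-promoted, palladium-catalysed Hiyama coupling of F2 with F4 replaces silicon on C11 by C12 with retention and frees O8, which gives 14.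

**Step 7.**
- What may go wrong: deprotonation of the NH may deactivate the carbonyl, so that acyl substitution is slow. Long heating with base may then start condensation at the acidic thiazolylacetate CH2 or isomerisation of the diene.
- Fallback: this sets out from 13 and comes back at 14. It changes the mechanism from acyl substitution to dealkoxylation. Trichlorosilane and triethylamine cleave the NH carbamate to the ring-opened isocyanate dichlorosilyl ether F5. A methanol quench then adds to the isocyanate and removes the silyl group, which gives 14 without any alkoxide base.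

**Step 9.**
- What may go wrong: the basic ylide may enolise the heteroarylacetaldehyde, which leads to self-condensation. The Z selectivity may also erode.
- Fallback: this sets out from 15 and comes back at 18. A Stork–Zhao olefination with the less basic iodomethylene ylide gives the (Z)-alkenyl iodide F6. A Stille coupling with allyltributylstannane then forms C3′–C4′ with retention of geometry.

**Step 8.**
- What may go wrong: the aluminium hemiacetal may collapse early, with over-reduction to the alcohol. The crude aldehyde may be lost on work-up.
- Fallback: this sets out from 14 and comes back at 15. Full reduction with LiBH4 gives the primary alcohol F7. A primary-selective TEMPO/PhI(OAc)2 oxidation, which leaves the hindered C8 alcohol alone, then gives 15 just before use.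

**Step 5.**
- What may go wrong: the neopentylic secondary alcohol may add slowly, so that the isocyanate is consumed by trimerisation or by traces of water.
- Fallback: this sets out from 7 and comes back at 11. It activates the other partner. 4-Nitrophenyl chloroformate and pyridine convert 7 into the mixed carbonate F8, which but-3-yn-1-amine opens to 11.

## Further compounds

F1 | step 6 | methyl 2-{2-[(3R)-3-[dimethyl(vinyl)silyloxy]-2-methylhex-5-en-2-yl]-1,3-thiazol-4-yl}acetate | COC(=O)Cc1csc(C(C)(C)[C@H](O[Si](C)(C)C=C)CC=C)n1
F2 | step 6 | methyl 2-(2-{2-[(6R)-2,2-dimethyl-5,6-dihydro-2H-1,2-oxasilin-6-yl]propan-2-yl}-1,3-thiazol-4-yl)acetate | COC(=O)Cc1csc(C(C)(C)[C@H]2CC=C[Si](C)(C)O2)n1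
F3 | step 6 | methyl but-3-yn-1-ylcarbamate | COC(=O)NCCC#C
F4 | step 6 | methyl (3-iodobut-3-en-1-yl)carbamate | COC(=O)NCCC(I)=C
F5 | step 7 | methyl 2-{2-[(3R,5Z)-3-(dichlorosilyloxy)-9-isocyanato-2-methyl-7-methylidenenon-5-en-2-yl]-1,3-thiazol-4-yl}acetate | COC(=O)Cc1csc(C(C)(C)[C@H](O[SiH](Cl)Cl)C/C=C\C(=C)CCN=C=O)n1
F6 | step 9 | methyl N-[(4Z,7R)-7-hydroxy-8-{4-[(2Z)-3-iodoprop-2-en-1-yl]-1,3-thiazol-2-yl}-8-methyl-3-methylidenenon-4-en-1-yl]carbamate | I/C=C\Cc1csc(C(C)(C)[C@H](O)C/C=C\C(=C)CCNC(=O)OC)n1
F7 | step 8 | methyl N-[(4Z,7R)-7-hydroxy-8-[4-(2-hydroxyethyl)-1,3-thiazol-2-yl]-8-methyl-3-methylidenenon-4-en-1-yl]carbamate | OCCc1csc(C(C)(C)[C@H](O)C/C=C\C(=C)CCNC(=O)OC)n1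
F8 | step 5 | methyl 2-{2-[(3R)-2-methyl-3-(4-nitrophenoxycarbonyloxy)hex-5-en-2-yl]-1,3-thiazol-4-yl}acetate | COC(=O)Cc1csc(C(C)(C)[C@H](OC(=O)Oc2ccc([N+](=O)[O-])cc2)CC=C)n1
A1 | alternative 1 | methyl 2-{2-[(3R,5Z)-3-(tert-butyldimethylsilyloxy)-6-iodo-2-methylhex-5-en-2-yl]-1,3-thiazol-4-yl}acetate | COC(=O)Cc1csc(C(C)(C)[C@H](O[Si](C)(C)C(C)(C)C)C/C=C\I)n1
A2 | alternative 1 | methyl [3-(tributylstannyl)but-3-en-1-yl]carbamate | COC(=O)NCCC(=C)[Sn](CCCC)(CCCC)CCCC
A3 | alternative 2 | 2-{4-[(2Z)-hexa-2,5-dien-1-yl]-1,3-thiazol-2-yl}-2-methylpropanal | C=CC/C=C\Cc1csc(C(C)(C)C=O)n1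
A4 | alternative 2 | (6R)-6-(2-{4-[(2Z)-hexa-2,5-dien-1-yl]-1,3-thiazol-2-yl}propan-2-yl)-5,6-dihydro-2H-pyran-2-one | C=CC/C=C\Cc1csc(C(C)(C)[C@H]2CC=CC(=O)O2)n1
A5 | alternative 2 | (3R,5Z)-2-{4-[(2Z)-hexa-2,5-dien-1-yl]-1,3-thiazol-2-yl}-2-methyl-7-[(trimethylsilyl)methyl]octa-5,7-dien-3-ol | C=CC/C=C\Cc1csc(C(C)(C)[C@H](O)C/C=C\C(=C)C[Si](C)(C)C)n1
A6 | alternative 3 | methyl N-[(4Z,7R)-9-amino-7-hydroxy-8,8-dimethyl-3-methylidene-9-sulfanylidenenon-4-en-1-yl]carbamate | NC(=S)C(C)(C)[C@H](O)C/C=C\C(=C)CCNC(=O)OC
A7 | alternative 3 | (4Z)-1-bromoocta-4,7-dien-2-one | C=CC/C=C\CC(=O)CBr
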